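**Plan**
- Retrosynthesis: remove the O5 and O4''' benzyl groups and the O7–Si–O5'' bridge, cut the C8–C6'' biaryl bond inside that bridge, then cut the two Si–O bonds and C8–Br. This leads back to acacetin, genkwanin and t-Bu2Si(OTf)2.
- Enabling feature: the C8–C6'' bond has 7-OH (ring A, acacetin half) on one side and 5''-OH (ring A, genkwanin half) on the other. Silicon between these two oxygens holds C8 over C6'', the only C–H ortho to O5'', since the other ortho carbon is the fusion atom C4a''.
- Forward: both chromone systems come ready-made. Acacetin is protected (7-O-MOM, 5-O-Bn), brominated at C8 and unmasked at O7. Genkwanin is benzylated at O4'''. The two phenols are joined through silicon, palladium closes the temporary seven-membered dioxasilepine, and fluoride followed by hydrogenolysis unmasks the target.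
- Stereochemistry: there is no stereocentre, and the C8–C6'' axis carries no descriptor in the target, so it is formed without control.

Key step: step 7

Remark: unprimed locants are the acacetin half, double-primed the genkwanin half, triple-primed its 2-aryl ring. The axis is taken as racemic. Acacetin, genkwanin and di-tert-butylsilyl bis(triflate) are taken as commercial.

Step 1
Reactants: 1 acacetin
Product: 2 7-O-(methoxymethyl)acacetin
Conditions: MOMCl (1.1 equiv), i-Pr2NEt, CH2Cl2/DMF, 0 °C to rt
Reagents that add atoms: chloromethyl methyl ether, COCCl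
Why: Williamson-type O-alkylation that should occur only at the acidic 7-OH, because the 5-OH is held in a hydrogen bond to the C4 carbonyl.

Step 2
Reactants: 2 7-O-(methoxymethyl)acacetin
Product: 3 5-O-benzyl-7-O-(methoxymethyl)acacetin
Conditions: BnBr, K2CO3, tetrabutylammonium iodide (cat.), DMF, 60 °C
Reagents that add atoms: benzyl bromide, BrCc1ccccc1
Why: Williamson ether synthesis under the forcing conditions usual for the hydrogen-bonded 5-OH of flavones, which removes the only acidic proton of this half and the ortho-directing free 5-OH before halogenation.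

Step 3
Reactants: 3 5-O-benzyl-7-O-(methoxymethyl)acacetin
Product: 4 5-O-benzyl-8-bromo-7-O-(methoxymethyl)acacetin
Conditions: NBS (1.05 equiv), DMF, 0 °C to rt, dark
Reagents that add atoms: N-bromosuccinimide, BrN1C(=O)CCC1=O
Why: Electrophilic aromatic bromination of the most electron-rich ring, which in 5,7-dialkoxyflavones goes to C8 (ortho to O7, para to O5) in preference to C6 flanked by two alkoxy groups.

Step 4
Reactants: 4 5-O-benzyl-8-bromo-7-O-(methoxymethyl)acacetin
Product: 5 5-O-benzyl-8-bromoacacetin (free 7-OH)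
Conditions: conc. HCl (cat.), MeOH/THF, 45 °C
Reagents that add atoms: none
Why: Acid-catalysed acetal exchange (methanolysis) of the aryl MOM ether, under which the aryl benzyl ether, the aryl bromide and the methyl ether should be inert.

Step 5
Reactants: 6 genkwanin
Product: 7 4'''-O-benzylgenkwanin
Conditions: BnBr (1.05 equiv), K2CO3, acetone, reflux
Reagents that add atoms: benzyl bromide, BrCc1ccccc1
Why: Williamson ether synthesis at the only phenol not hydrogen-bonded to the carbonyl, so the 5''-OH should remain free.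

Step 6
Reactants: 7 4'''-O-benzylgenkwanin; 8 di-tert-butylsilyl bis(trifluoromethanesulfonate); 5 5-O-benzyl-8-bromoacacetin
Product: 10 [5-benzyloxy-8-bromo-2-(4-methoxyphenyl)-4-oxo-4H-chromen-7-yl]oxy{[2-(4-benzyloxyphenyl)-7-methoxy-4-oxo-4H-chromen-5-yl]oxy}di-tert-butylsilane, via silyl triflate 9 (not isolated)
Conditions: 7, t-Bu2Si(OTf)2 (1.0 equiv), Et3N, CH2Cl2, 0 °C to rt; then 5, Et3N, DMAP (cat.), DMF, 50 °C
Reagents that add atoms: di-tert-butylsilyl bis(trifluoromethanesulfonate), CC(C)(C)[Si](OS(=O)(=O)C(F)(F)F)(OS(=O)(=O)C(F)(F)F)C(C)(C)C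
Why: Sequential nucleophilic substitution at silicon (O-silylation with a silyl triflate) in which the very electrophilic bis(triflate) silylates the poorly nucleophilic 5''-OH once, and the hindered remaining Si–OTf is displaced only by the more nucleophilic 7-phenoxide of 5 under DMAP catalysis.

Step 7
Reactants: 10 bis(aryloxy)di-tert-butylsilane
Product: 11 7,5''-O-(di-tert-butylsilylene)-5,4'''-di-O-benzyl derivative of the target (dibenzo[d,f][1,3,2]dioxasilepine)
Conditions: Pd(OAc)2 (10 mol %), PCy3·HBF4 (20 mol %), Cs2CO3 (2 equiv), p-xylene, 130 °C, argon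
Reagents that add atoms: none
Why: Zerovalent palladium formed from Pd(OAc)2 and PCy3 inserts into C8–Br, the O7–Si–O5'' bridge holds the divalent arylpalladium bromide over C6''–H, carbonate-assisted concerted metalation–deprotonation gives an eight-membered diarylpalladium ring, and reductive elimination forms C8–C6''. The closest known reaction type is the silicon-tethered palladium-catalysed intramolecular C–H arylation of unsymmetrical bis(aryloxy)di-tert-butylsilanes to dibenzo[d,f][1,3,2]dioxasilepines, which also gives binaphthol-type biaryls with four ortho substituents. The seven-membered ring C7–O–Si–O–C5''–C6''–C8 closes by aryl–aryl reductive elimination from that palladacycle, that is, by intramolecular direct arylation of C6'' by C8. No stereocentre arises and the C8–C6'' axis forms without control, which the target allows. The selectivity needed is C8 to C6'': bromine fixes C8, and O5'' has C6'' as its only ortho C–H because the other ortho carbon is the fusion atom C4a'', while C6–H, C8''–H and the C3 and C3'' hydrogens are out of reach of the tether. With O5 and O4''' benzylated the substrate has no acidic OH, so Cs2CO3 serves only the C–H cleavage and the tert-butyl groups shield silicon from carbonate.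

Step 8
Reactants: 11 silylene-bridged dibenzyl biflavone
Product: 12 5-benzyloxy-7-hydroxy-8-[2-(4-benzyloxyphenyl)-5-hydroxy-7-methoxy-4-oxo-4H-chromen-6-yl]-2-(4-methoxyphenyl)-4H-chromen-4-one
Conditions: n-Bu4NF (2.5 equiv), AcOH (2.5 equiv), THF, 0 °C to rt
Reagents that add atoms: none
Why: Fluoride-induced desilylation of both aryl–O–Si bonds, driven by Si–F bond formation and buffered by acetic acid, which should leave benzyl and methyl ethers untouched.

Step 9
Reactants: 12 5,4'''-di-O-benzyl biflavone
Product: 13 5,7-dihydroxy-8-[5-hydroxy-2-(4-hydroxyphenyl)-7-methoxy-4-oxo-4H-chromen-6-yl]-2-(4-methoxyphenyl)-4H-chromen-4-one (target)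
Conditions: H2 (1 atm), 10% Pd/C, THF/MeOH, rt
Reagents that add atoms: none
Why: Catalytic hydrogenolysis of the two aryl benzyl ethers, under which the aryl-conjugated C2=C3 bonds of both flavone units and the methyl ethers normally survive.

**Compound list**
1 | acacetin (5,7-dihydroxy-4'-methoxyflavone) | COc1ccc(cc1)-c1cc(=O)c2c(O)cc(O)cc2o1 | starting material
2 | 7-O-(methoxymethyl)acacetin | COc1ccc(cc1)-c1cc(=O)c2c(O)cc(OCOC)cc2o1 | intermediate
3 | 5-O-benzyl-7-O-(methoxymethyl)acacetin | COc1ccc(cc1)-c1cc(=O)c2c(OCc3ccccc3)cc(OCOC)cc2o1 | intermediate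
4 | 5-O-benzyl-8-bromo-7-O-(methoxymethyl)acacetin | COc1ccc(cc1)-c1cc(=O)c2c(OCc3ccccc3)cc(OCOC)c(Br)c2o1 | intermediate
5 | 5-O-benzyl-8-bromoacacetin | COc1ccc(cc1)-c1cc(=O)c2c(OCc3ccccc3)cc(O)c(Br)c2o1 | intermediate
6 | genkwanin (5,4'-dihydroxy-7-methoxyflavone) | COc1cc(O)c2c(c1)oc(cc2=O)-c1ccc(O)cc1 | starting material
7 | 4'''-O-benzylgenkwanin | COc1cc(O)c2c(c1)oc(cc2=O)-c1ccc(OCc3ccccc3)cc1 | intermediate
8 | di-tert-butylsilyl bis(trifluoromethanesulfonate) | CC(C)(C)[Si](OS(=O)(=O)C(F)(F)F)(OS(=O)(=O)C(F)(F)F)C(C)(C)C | starting material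
9 | 5''-O-[di-tert-butyl(trifluoromethanesulfonyloxy)silyl]-4'''-O-benzylgenkwanin | COc1cc(O[Si](OS(=O)(=O)C(F)(F)F)(C(C)(C)C)C(C)(C)C)c2c(c1)oc(cc2=O)-c1ccc(OCc3ccccc3)cc1 | intermediate
10 | di-tert-butylsilylene-bridged 5-O-benzyl-8-bromoacacetin (through O7) and 4'''-O-benzylgenkwanin (through O5'') | COc1ccc(cc1)-c1cc(=O)c2c(OCc3ccccc3)cc(O[Si](Oc3cc(OC)cc4oc(-c5ccc(OCc6ccccc6)cc5)cc(=O)c34)(C(C)(C)C)C(C)(C)C)c(Br)c2o1 | intermediate
11 | 7,5''-O-(di-tert-butylsilylene)-5,4'''-di-O-benzyl derivative of the target | COc1ccc(cc1)-c1cc(=O)c2c(OCc3ccccc3)cc3O[Si](C(C)(C)C)(C(C)(C)C)Oc4c(-c3c2o1)c(OC)cc5oc(-c6ccc(OCc7ccccc7)cc6)cc(=O)c45 | intermediate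
12 | 5,4'''-di-O-benzyl derivative of the target | COc1ccc(cc1)-c1cc(=O)c2c(OCc3ccccc3)cc(O)c(-c3c(OC)cc4oc(-c5ccc(OCc6ccccc6)cc5)cc(=O)c4c3O)c2o1 | intermediate
13 | acacetin-(8→6'')-genkwanin, CNP0253922.0 | COc1ccc(-c2cc(=O)c3c(O)cc(O)c(-c4c(OC)cc5oc(-c6ccc(O)cc6)cc(=O)c5c4O)c3o2)cc1 | target

**Step count**
Total: 9 steps. Longest linear sequence: 8 steps (steps 1, 2, 3, 4, 6, 7, 8, 9).

**Steps most likely to fail**

Step 7. The arylpalladium bromide may lose bromine by protonation, or carbonate may cleave the Si–O bonds before the crowded C6''–H is metalated. The fallback replaces C–H activation by a reductive coupling of two carbon–halogen bonds on the same tether. Setting out from 7, iodination with N-iodosuccinimide in DMF, ortho to the free 5''-OH as is usual for 5-hydroxy-7-methoxyflavones, would give 6''-iodo-4'''-O-benzylgenkwanin F1. The protocol of step 6 with 8 and 5 would lead through the iodinated silyl triflate F2 to the bromo-iodo bis(aryloxy)silane F3. An intramolecular Ullmann-type reductive aryl–aryl coupling with stoichiometric zerovalent nickel (Ni(cod)2, 2,2'-bipyridine, DMF, 60 °C) would then close the same seven-membered ring and come back to the route at 11.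

Step 6. Silylation of the hydrogen-bonded 5''-OH may stay incomplete, the aryl silyl ether next to the carbonyl may hydrolyse on isolation, or both triflates may be displaced by the same phenol. The fallback gives up the bridge and makes C8–C6'' by an intermolecular Suzuki–Miyaura coupling. Setting out from 4, Miyaura borylation (bis(pinacolato)diboron, PdCl2(dppf), KOAc, dioxane, 90 °C) would give the 8-pinacolboronate F4. Compound 7 would be iodinated to the 6''-iodide F1 as described above. Coupling of F4 with F1 (Pd2(dba)3, SPhos, K3PO4, toluene/water, 100 °C) would give the 7-O-(methoxymethyl)-5,4'''-di-O-benzyl biflavone F5. Methanolysis (HCl, MeOH/THF) would come back to the route at 12.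

Step 3. Bromination may go to C6 or occur twice, or traces of acid may remove the MOM group and so redirect the halogenation. The fallback changes the electrophile and the halide carried into the key step. Setting out from 3, silver-assisted iodination (I2, AgO2CCF3, NaHCO3, CH2Cl2, 0 °C), which is selective for C8 in 5,7-dialkoxyflavones, would give the 8-iodide F6. Methanolysis as in step 4 would give 5-O-benzyl-8-iodoacacetin F7. Tethering to 9 as in step 6 would give the iodo bis(aryloxy)silane F8. The conditions of step 7, with easier oxidative addition into C–I, would come back to the route at 11.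

**Further compounds**
F1 | step 7 | 6''-iodo-4'''-O-benzylgenkwanin | COc1c(I)c(O)c2c(c1)oc(cc2=O)-c1ccc(OCc3ccccc3)cc1
F2 | step 7 | 5''-O-[di-tert-butyl(trifluoromethanesulfonyloxy)silyl]-6''-iodo-4'''-O-benzylgenkwanin | COc1c(I)c(O[Si](OS(=O)(=O)C(F)(F)F)(C(C)(C)C)C(C)(C)C)c2c(c1)oc(cc2=O)-c1ccc(OCc3ccccc3)cc1
F3 | step 7 | di-tert-butylsilylene-bridged 5-O-benzyl-8-bromoacacetin and 6''-iodo-4'''-O-benzylgenkwanin | COc1ccc(cc1)-c1cc(=O)c2c(OCc3ccccc3)cc(O[Si](Oc3c(I)c(OC)cc4oc(-c5ccc(OCc6ccccc6)cc5)cc(=O)c34)(C(C)(C)C)C(C)(C)C)c(Br)c2o1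
F4 | step 6 | 5-O-benzyl-7-O-(methoxymethyl)acacetin-8-boronic acid pinacol ester | COc1ccc(cc1)-c1cc(=O)c2c(OCc3ccccc3)cc(OCOC)c(B3OC(C)(C)C(C)(C)O3)c2o1
F5 | step 6 | 7-O-(methoxymethyl)-5,4'''-di-O-benzyl derivative of the target | COc1ccc(cc1)-c1cc(=O)c2c(OCc3ccccc3)cc(OCOC)c(-c3c(OC)cc4oc(-c5ccc(OCc6ccccc6)cc5)cc(=O)c4c3O)c2o1
F6 | step 3 | 5-O-benzyl-8-iodo-7-O-(methoxymethyl)acacetin | COc1ccc(cc1)-c1cc(=O)c2c(OCc3ccccc3)cc(OCOC)c(I)c2o1
F7 | step 3 | 5-O-benzyl-8-iodoacacetin | COc1ccc(cc1)-c1cc(=O)c2c(OCc3ccccc3)cc(O)c(I)c2o1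
F8 | step 3 | di-tert-butylsilylene-bridged 5-O-benzyl-8-iodoacacetin and 4'''-O-benzylgenkwanin | COc1ccc(cc1)-c1cc(=O)c2c(OCc3ccccc3)cc(O[Si](Oc3cc(OC)cc4oc(-c5ccc(OCc6ccccc6)cc5)cc(=O)c34)(C(C)(C)C)C(C)(C)C)c(I)c2o1
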